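The C15 chain (C1′ on the resorcinol ring) is cut between C6′ and the allylic C7′. The key step is a copper-catalysed, SN2-selective sp3–sp3 coupling at −78 °C of a 6-arylhexyl Grignard reagent with (2Z,4R)-1-bromonon-2-en-4-yl acetate; in one operation it joins both halves with the Z-C8′=C9′ alkene, the C10′ stereocentre and the C10′ acetate already in place. It exploits the allylic activation of the C7′–Br bond by the C8′=C9′ alkene, which lets the primary bromide react while the secondary acetate stays. The bromoacetate comes from a temporary ring: C7′–C10′ and the C10′ oxygen form a 2,5-dihydrofuran (metathesis fixes Z), opened by acetyl bromide.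

Key step: step 6

Remark: the target's C10′ centre is (R); (R)-oct-1-en-3-ol of high enantiomeric purity is taken as a commercial starting material and supplies this centre, whose C–O bond is never broken in the route.

Step 1
Reactants: 1 (R)-oct-1-en-3-ol
Product: 2 (R)-3-(allyloxy)oct-1-ene
Conditions: NaH (1.2 equiv), allyl bromide (1.3 equiv), Bu4NI (cat.), THF, 0 °C to rt
Reagents that add atoms: allyl bromide, C=CCBr
Why: Williamson ether synthesis, in which deprotonated 1 should displace bromide from allyl bromide by SN2 without involving the carbinol stereocentre.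

Step 2
Reactants: 2 (R)-3-(allyloxy)oct-1-ene
Product: 3 (R)-2-pentyl-2,5-dihydrofuran
Conditions: Grubbs II catalyst (2 mol%), CH2Cl2 (0.05 M), 40 °C
Reagents that add atoms: none
Why: Ring-closing olefin metathesis of the 1,6-diene should close the five-membered ring with loss of ethene, and the ring forces the new double bond to be cis, which later becomes the Z alkene of the target.

Step 3
Reactants: 3 (R)-2-pentyl-2,5-dihydrofuran
Product: 4 (2Z,4R)-1-bromonon-2-en-4-yl acetate
Conditions: AcBr (1.5 equiv), CH2Cl2, 0 °C to rt, dark, no Lewis acid; used at once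
Reagents that add atoms: acetyl bromide, CC(=O)Br
Why: Acylative ether cleavage, in which O-acetylation gives an acyloxonium bromide that bromide should open by SN2 at the unhindered ring CH2 and not at the pentyl-bearing carbon (both ring C–O bonds lie in the plane of the alkene, which disfavours allyl-cation formation and SN2′ attack), so the (R) C–O bond is kept and the ring geometry is delivered as the Z alkene.

Step 4
Reactants: 5 5-bromobenzene-1,3-diol
Product: 6 1-bromo-3,5-bis(tert-butyldimethylsilyloxy)benzene
Conditions: TBSCl (2.4 equiv), imidazole (5 equiv), DMF, rt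
Reagents that add atoms: tert-butyldimethylsilyl chloride (TBSCl), CC(C)(C)[Si](C)(C)Cl
Why: Standard imidazole-promoted silylation of both phenols, chosen because aryl silyl ethers tolerate Grignard reagents and are later removed by fluoride without touching an acetate.

Step 5
Reactants: 6 1-bromo-3,5-bis(tert-butyldimethylsilyloxy)benzene; 7 1-bromo-6-chlorohexane
Product: 9 1-(6-chlorohexyl)-3,5-bis(tert-butyldimethylsilyloxy)benzene, via arylmagnesium bromide 8 (not isolated)
Conditions: Mg, LiCl, THF, rt; then 7 (1.5 equiv), Li2CuCl4 (3 mol%), THF, 0 °C to rt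
Reagents that add atoms: none
Why: Magnesium insertion into the aryl bromide followed by a copper-catalysed Grignard–alkyl halide coupling (Kochi-type) should engage only the C–Br end of 7, since primary alkyl chlorides are inert under these conditions.

Step 6
Reactants: 9 1-(6-chlorohexyl)-3,5-bis(tert-butyldimethylsilyloxy)benzene; 4 (2Z,4R)-1-bromonon-2-en-4-yl acetate
Product: 11 (8Z,10R)-1-[3,5-bis(tert-butyldimethylsilyloxy)phenyl]pentadec-8-en-10-yl acetate, via alkylmagnesium chloride 10 (not isolated)
Conditions: Mg (activated with 1,2-dibromoethane), THF, reflux; then added dropwise (1.15 equiv) to 4, Li2CuCl4 (5 mol%), THF, −78 °C; NH4Cl quench at −78 °C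
Reagents that add atoms: none
Why: Copper-catalysed allyl–alkyl Grignard coupling (Kochi-type, Li2CuCl4): the cuprate formed from 10 should add oxidatively to the allylic C–Br bond of 4, and the allylcopper(III) species should eliminate reductively at the primary carbon to form the C6′–C7′ bond. The closest known reaction type is the SN2-selective coupling of primary (Z)-allylic halides with alkyl Grignard reagents under Li2CuCl4 catalysis in THF. No ring is closed and no stereocentre is created; the (R) centre of 4 is a spectator whose C–O bond is not touched. The step needs regioselectivity (SN2 over SN2′), which the Li2CuCl4/THF conditions and the branched, acetoxy-bearing carbon next to the γ-position should secure. It needs retention of the Z alkene, which fast reductive elimination at −78 °C should secure before any syn/anti equilibration of the allyl unit. It needs chemoselectivity for bromide over acetate, which the far higher reactivity of a primary allylic bromide at −78 °C under slow addition of 10 should secure, while the aryl silyl ethers are inert to Grignard reagents.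

Step 7
Reactants: 11 (8Z,10R)-1-[3,5-bis(tert-butyldimethylsilyloxy)phenyl]pentadec-8-en-10-yl acetate
Product: 12 (8Z,10R)-1-(3,5-dihydroxyphenyl)pentadec-8-en-10-yl acetate (CNP0315732.1)
Conditions: KHF2 (3 equiv), MeOH, rt
Reagents that add atoms: none
Why: Bifluoride cleaves aryl silyl ethers (phenoxide is a good leaving group from silicon) under near-neutral conditions, so the allylic acetate and the Z alkene should stay untouched.

Compound list
1 | (R)-oct-1-en-3-ol | CCCCC[C@H](C=C)O | starting material
2 | (R)-3-(allyloxy)oct-1-ene | CCCCC[C@H](C=C)OCC=C | intermediate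
3 | (R)-2-pentyl-2,5-dihydrofuran | CCCCC[C@H]1OCC=C1 | intermediate
4 | (2Z,4R)-1-bromonon-2-en-4-yl acetate | CCCCC[C@H](/C=C\CBr)OC(C)=O | intermediate
5 | 5-bromobenzene-1,3-diol | Oc1cc(O)cc(Br)c1 | starting material
6 | 1-bromo-3,5-bis(tert-butyldimethylsilyloxy)benzene | CC(C)(C)[Si](C)(C)Oc1cc(Br)cc(O[Si](C)(C)C(C)(C)C)c1 | intermediate
7 | 1-bromo-6-chlorohexane | ClCCCCCCBr | starting material
8 | [3,5-bis(tert-butyldimethylsilyloxy)phenyl]magnesium bromide | Br[Mg]c1cc(O[Si](C)(C)C(C)(C)C)cc(O[Si](C)(C)C(C)(C)C)c1 | intermediate
9 | 1-(6-chlorohexyl)-3,5-bis(tert-butyldimethylsilyloxy)benzene | ClCCCCCCc1cc(O[Si](C)(C)C(C)(C)C)cc(O[Si](C)(C)C(C)(C)C)c1 | intermediate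
10 | {6-[3,5-bis(tert-butyldimethylsilyloxy)phenyl]hexyl}magnesium chloride | Cl[Mg]CCCCCCc1cc(O[Si](C)(C)C(C)(C)C)cc(O[Si](C)(C)C(C)(C)C)c1 | intermediate
11 | (8Z,10R)-1-[3,5-bis(tert-butyldimethylsilyloxy)phenyl]pentadec-8-en-10-yl acetate | CCCCC[C@H](/C=C\CCCCCCCc1cc(O[Si](C)(C)C(C)(C)C)cc(O[Si](C)(C)C(C)(C)C)c1)OC(C)=O | intermediate
12 | (8Z,10R)-1-(3,5-dihydroxyphenyl)pentadec-8-en-10-yl acetate | CCCCC[C@H](/C=C\CCCCCCCc1cc(O)cc(O)c1)OC(C)=O | target

Total step count: 7
Longest linear sequence: 5 steps (steps 1, 2, 3, 6, 7)

Steps most likely to fail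

Step 6. The alkyl group may be delivered to the internal carbon (SN2′), the Z geometry may erode through equilibration of the allylic bromide or of the allylcopper intermediate, or the Grignard reagent may attack the acetate. The fallback replaces the copper coupling by a sulfone-anion alkylation and reductive desulfonylation; it sets out from 9 (and uses 4) and comes back at 11. Chloride 9 is heated with sodium benzenesulfinate (NaI cat., DMF, 70 °C) to give {[6-(3,5-bis(tert-butyldimethylsilyloxy)phenyl)hexyl]sulfonyl}benzene F1. Deprotonation with n-BuLi (THF, −78 °C) gives the α-lithio sulfone F2, which should be alkylated at −78 °C by bromide 4 in a direct SN2 reaction at the primary allylic carbon. This gives (8Z,10R)-1-[3,5-bis(tert-butyldimethylsilyloxy)phenyl]-6-(phenylsulfonyl)pentadec-8-en-10-yl acetate F3 as a mixture of epimers at the sulfone carbon. Buffered sodium amalgam (Na2HPO4, MeOH/THF, −20 °C) then removes the sulfonyl group and gives 11.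

Step 3. The acyloxonium ion may open at the wrong C–O bond through an ionising pathway, or bromide may isomerise the allylic bromide (Z to E, or allylic transposition). The fallback builds the same bromoacetate through a lactone ring and an enzymatic differentiation; it sets out from 1 and comes back at 4. Alcohol 1 is esterified with acryloyl chloride (Et3N, CH2Cl2, 0 °C) to (R)-oct-1-en-3-yl acrylate F4. Ring-closing metathesis (Grubbs II, CH2Cl2, reflux) should give (R)-5-pentylfuran-2(5H)-one F5, in which the ring fixes the cis alkene. DIBAL-H (excess, CH2Cl2, −78 °C to rt) should reduce the lactone to (2Z,4R)-non-2-ene-1,4-diol F6. Acetylation (Ac2O, pyridine, DMAP) gives (2Z,4R)-non-2-ene-1,4-diyl diacetate F7. Lipase-catalysed methanolysis (immobilised Candida antarctica lipase B, MeOH, MTBE, rt) should remove only the primary acetate and give (2Z,4R)-1-hydroxynon-2-en-4-yl acetate F8. Appel bromination (CBr4, PPh3, CH2Cl2, −20 °C) then gives 4.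

Step 5. Magnesium insertion into the electron-rich aryl bromide may be sluggish, and homocoupling or a second alkylation may compete. The fallback attaches the chain by an sp2–sp coupling and reduction; it sets out from 6 and comes back at 9. Sonogashira coupling of 6 with commercial 6-chlorohex-1-yne (PdCl2(PPh3)2, CuI, Et3N, THF, 70 °C) should give 1-(6-chlorohex-1-yn-1-yl)-3,5-bis(tert-butyldimethylsilyloxy)benzene F9. Hydrogenation of the alkyne (H2, Pd/C, EtOAc, rt) gives 9.

Further compounds
F1 | step 6 | {[6-(3,5-bis(tert-butyldimethylsilyloxy)phenyl)hexyl]sulfonyl}benzene | O=S(=O)(CCCCCCc1cc(O[Si](C)(C)C(C)(C)C)cc(O[Si](C)(C)C(C)(C)C)c1)c1ccccc1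
F2 | step 6 | α-lithio derivative of sulfone F1 (not isolated) | [Li]C(CCCCCc1cc(O[Si](C)(C)C(C)(C)C)cc(O[Si](C)(C)C(C)(C)C)c1)S(=O)(=O)c1ccccc1
F3 | step 6 | (8Z,10R)-1-[3,5-bis(tert-butyldimethylsilyloxy)phenyl]-6-(phenylsulfonyl)pentadec-8-en-10-yl acetate, both C6 epimers | CCCCC[C@H](/C=C\CC(CCCCCc1cc(O[Si](C)(C)C(C)(C)C)cc(O[Si](C)(C)C(C)(C)C)c1)S(=O)(=O)c1ccccc1)OC(C)=O
F4 | step 3 | (R)-oct-1-en-3-yl acrylate | CCCCC[C@H](C=C)OC(=O)C=C
F5 | step 3 | (R)-5-pentylfuran-2(5H)-one | CCCCC[C@H]1OC(=O)C=C1
F6 | step 3 | (2Z,4R)-non-2-ene-1,4-diol | CCCCC[C@H](/C=C\CO)O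
F7 | step 3 | (2Z,4R)-non-2-ene-1,4-diyl diacetate | CCCCC[C@H](/C=C\COC(C)=O)OC(C)=O
F8 | step 3 | (2Z,4R)-1-hydroxynon-2-en-4-yl acetate | CCCCC[C@H](/C=C\CO)OC(C)=O
F9 | step 5 | 1-(6-chlorohex-1-yn-1-yl)-3,5-bis(tert-butyldimethylsilyloxy)benzene | ClCCCCC#Cc1cc(O[Si](C)(C)C(C)(C)C)cc(O[Si](C)(C)C(C)(C)C)c1
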